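The readings are calculated on assumed constants.

The substrate left over in the violet flask is what the next hand inherits, so here is the flask, with what is asked of it.

| setting | violet | teal | flask |
|---|---|---|---|
| substrate | 20 mM | 30 mM | 20 mM |
| gas | 13 mM (held) | 13 mM (held) | 13 mM (held) |
| temperature | 0 °C | −15 °C | 0 °C |
| remark | the very flask that is asked about, followed so far | run made earlier |  |
| time |  |  | 8.0 d |

| run | time / d | target / % |
|---|---|---|
| violet | 0.625 | 9 |
| violet | 1.04 | 18 |
| violet | 1.67 | 25 |
| violet | 2.50 | 29 |
| violet | 3.00 | 31 |
| violet | 5.00 | 33 |
| violet | 8.00 | 32 |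
| teal | 2.50 | 14 |
| teal | 4.00 | 17 |
| teal | 6.00 | 19 |
| teal | 8.00 | 15 |
| teal | 12.0 | 16 |
| teal | 20.0 | 17 |
| teal | 30.0 | 22 |

(scatter of a reading: 1.5 percentage points)

- gamma: at 8.0 d raise the temperature by 20 K, then wait 2.5 d
- zeta: at 8.0 d take out 90 % of the released group then present, then wait 2.5 d
- epsilon: change nothing and wait 2.5 d more
- delta: at 8.0 d add substrate, 50.0 % of the amount charged, then wait 2.5 d

- the volume of additions can be left aside
- what was read earlier has a scatter of 1.5 percentage points, one standard deviation
- at the start none of the gas is in solution

* target, in percent of the substrate first charged, at 8.0 d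
* which option adds most target ("none" when 2 percentage points or less is all one gets) (gamma / zeta / epsilon / delta / none)
* target present, in percent of the substrate first charged, after zeta
* target present, in percent of the substrate first charged, after delta

The last violet readings, 33 % and 32 %, stand against a scatter of 1.5 percentage points, so the flat end of the run can be solved by itself at about 32.5 %. That end gives 0.241, called Q: the plateau quotient, an apparent equilibrium constant, is target times released group over substrate times gas, with released group taken equal to target and substrate taken as charge less target. The early end joins on: target had passed half of that plateau by 1.04 d, and the wait of 2.5 d is 2.40 such spans. Leave the flask alone unless acting, since epsilon looks empty. On the enlarged charge, Q gives 41.3 % after delta. The teal run at 20.0 d gives 0.0804, a third of the violet Q, so warming looks strongest.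

The forecast, on the ground “I read the plateau as equilibrium”, says 32.5 %, gamma, 45 % after zeta, and 40 % after delta, a little below this reckoning.

The flask gives 33.2 %, 42.8 % after zeta and 43.6 % after delta, and gamma adds most, 15 points.

    gas ⇌ coupling partner, rate k1*(csat - [coupling partner]) (kL = 0.0689 h⁻¹)
    target ⇌ isomer of the product (K = 0.859, k = 0.230 h⁻¹, Ea = 90.0 kJ mol⁻¹, ΔH = −47.0 kJ mol⁻¹)
    substrate + coupling partner ⇌ target + released group (K = 0.820, k = 2.90 M⁻¹ h⁻¹, Ea = 61.0 kJ mol⁻¹, ΔH = 8.00 kJ mol⁻¹)
    (constants at 0 °C)

The neighbouring flask, the asked flask with 8.0 mM of substrate, gets 46.0 % from Q but holds 41.1 %, a gap of 4.9 points. Written with the amounts as they stand, substrate and released group included and coupling partner in place of gas, Q reads 0.819 in the flask. In the neighbouring flask, which holds 35.3 % of isomer of the product, it reads 0.819.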